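A small charge of substrate, 0.20 M in oak, ends with about the same fractions as 0.44 M in maple, and partner stood at 0.20 M in oak, alder and maple alike.

| flask | substrate | partner | remark | time |
|---|---|---|---|---|
| oak | 0.20 M | 0.20 M | run made earlier |  |
| alder | 0.28 M | 0.20 M | run made earlier |  |
| maple | 0.44 M | 0.20 M | run made earlier |  |
| south-west | 0.20 M (fed, over 8.0 d) | 0.200 M | all else is in the flask from the start; the feed brings no volume worth counting | 10 d |
| south-east | 0.20 M | 0.200 M (fed, over 20 h) | all else is in the flask from the start; the feed brings no volume worth counting | 10 d |
| north | 0.20 M | 0.200 M | everything together at the start | 10 d |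
| south | 0.20 M | 0.200 M (fed, over 8.0 d) | all else is in the flask from the start; the feed brings no volume worth counting | 10 d |

| run | time / d | target / % | side product A / % |
|---|---|---|---|
| oak | 1.25 | 4.7 | 2.7 |
| oak | 2.50 | 4.1 | 3.5 |
| oak | 4.00 | 3.8 | 3.1 |
| oak | 5.00 | 3.6 | 2.8 |
| oak | 6.00 | 3.6 | 3.0 |
| alder | 2.08 | 3.4 | 4.6 |
| alder | 4.00 | 3.6 | 2.7 |
| alder | 6.00 | 4.9 | 3.4 |
| alder | 8.00 | 3.9 | 3.3 |
| alder | 10.0 | 3.1 | 3.3 |
| maple | 0.833 | 49.4 | 3.2 |
| maple | 2.50 | 23.3 | 3.4 |
| maple | 5.00 | 3.3 | 2.8 |
| maple | 8.00 | 4.0 | 3.6 |
| maple | 10.0 | 3.5 | 4.0 |

(each reading ± 0.5 percentage points)

- a reading or a percentage of target counts all its forms, free or not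

1. the flask with the highest share of target in target plus side product A ("all alike" if they lie within 1.5 percentage points) (south-west / south-east / north / south / all alike)
2. share of target in target plus side product A at the end, south-west
3. share of target in target plus side product A at the end, south-east
4. share of target in target plus side product A at the end, north
5. share of target in target plus side product A at the end, south

The last two readings of each run average 3.62% of the charge as target and 3.33% as side product A. This second figure is the full-partner loss: the fraction of charged substrate ending as side product A while partner stands at its whole charge. The bench rule freezes partner, a pseudo-first-order reckoning. No run varied partner, so it is an assumption here that side product A takes one partner each and that the loss scales with the fraction of partner standing while substrate passes. Maple would then spend 7.33% of its partner, so freezing is fair. North and south-west hold their whole partner from the start, which gives a share of 52.0%.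

The rule stops where partner is itself fed. Maple already reads 3.2% side product A at 0.833 d, within the scatter of 0.5 percentage points of the full-partner loss, so the passage of substrate reads as over by then. Against the slow feed that time is a ratio of 0.104, so this reckoning puts the loss in south below 0.347% and the share above 91.2%. Against the quick feed the ratio is 1.00, so for south-east this reckoning gives nothing sharper than the frozen figure.

The forecast gave 53% for south-west, 53% for south-east, 54% for north and 62% for south, with south's range from 49% to 90%, and it named south: “Only south keeps substrate in excess late”. The reckoning here differs on south, where its share of 91.2% stands higher than that central figure.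

The flasks give 53.9% for south-west, 95.7% for south-east, 53.9% for north and 99.5% for south.

    substrate + partner → intermediate A (k = 0.00280 L mol⁻¹ min⁻¹)
    intermediate A → side product A (k = 0.00790 min⁻¹)
    substrate → target (k = 0.0160 min⁻¹)
    intermediate A → intermediate B (k = 5.60 × 10⁻⁵ min⁻¹)
    partner + intermediate B → side product B (k = 0.00580 L mol⁻¹ min⁻¹)
    intermediate B → side product C (k = 5.70 × 10⁻⁴ min⁻¹)
    crystals ⇌ target, rate k7*(cs7 - [target]) while solid is left; crystals form when [target] > cs7 (solubility = 21.0 mM, k = 0.0170 min⁻¹)
    target ⇌ isomer of the product (K = 24.0, k = 0.00700 min⁻¹)

South ends with 0.0187% side product A, less than the reckoned 0.347%, and north with 3.30%. The neighbouring flask is north with partner cut to 0.080 M, which is 0.400 equiv. The same reckoning scales the full-partner loss by 0.400, giving 1.33% of the charge and a share of 73.1%. That flask ends with 1.35% side product A, 96.6% of its partner left and a share of 74.5%.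

The data stem from a simulated flask for an exercise; the scatter is artificial.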